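## Retrosynthetic overview
1. The target comes from global MOM removal of a tris-MOM (2R,3R)-dihydroflavonol. That compound comes from an enantioselective Algar–Flynn–Oyamada (AFO) oxidative cyclisation of a 2'-hydroxychalcone, which forms the only new ring (the C ring) and sets the 2,3-trans stereochemistry.
2. The chalcone comes from Claisen–Schmidt condensation of 2'-hydroxy-6'-methoxy-3'-(hydrated lavandulyl)acetophenone with 2,4-bis(MOM-oxy)benzaldehyde.
3. Key disconnection: the Ar–CH2–C*H(isopropenyl) unit comes from an in-situ ortho-quinone methide (o-QM). It is generated by dearomatising the symmetric phloroacetophenone-derived benzylic alcohol, and the CH2 terminus is captured by a γ-substituted β-methylallylboronate. This sets the side-chain (R) centre.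
4. The allylboronate is made from 6-methylhept-5-en-2-one by MeMgBr addition, SeO2 allylic oxidation and Pd-catalysed borylation. The aromatic partners are phloroacetophenone and 2,4-dihydroxybenzaldehyde.

In steps 7 and 10 I take whichever (pseudo)enantiomers of the chiral catalysts give the (R) side-chain centre and the (2R,3R) ring centres, to be confirmed by a pilot screen. The target is 2,3-trans, as in (+)-taxifolin.

## Route

**Step 1**
Reactants: 1 (6-methylhept-5-en-2-one), 2 (MeMgBr)
Product: 3 (2,6-dimethylhept-5-en-2-ol)
Conditions: 2, Et2O, 0 °C → rt; then aq. NH4Cl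
Reagents that add atoms: MeMgBr, C[Mg]Br
Why: Grignard addition to the ketone builds the tertiary carbinol (the future CMe2OH), and the trisubstituted alkene is untouched.

**Step 2**
Reactants: 3, 4 (tert-butyl hydroperoxide)
Product: 5 ((E)-2,6-dimethylhept-2-ene-1,6-diol)
Conditions: SeO2 (10 mol %), 4 (2 equiv), CH2Cl2, 0 °C → rt
Reagents that add atoms: TBHP, CC(C)(C)OO (supplies the new OH oxygen)
Why: Riley allylic oxidation occurs at the methyl trans to the chain, giving the E-allylic alcohol (E/Z is enriched by chromatography), and the tertiary alcohol is inert.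

**Step 3**
Reactants: 5, 6 (B2pin2)
Product: 7 ((E)-allyl-Bpin, pinB–CH2–C(Me)=CH–CH2CH2–CMe2OH)
Conditions: 6 (1.5 equiv), Pd(OAc)2 (5 mol %), PPh3 (10 mol %), THF, 60 °C
Reagents that add atoms: B2pin2, CC1(C)OB(OC1(C)C)B1OC(C)(C)C(C)(C)O1
Why: Pd-catalysed direct borylation of an allylic alcohol (via a π-allyl-Pd and transmetalation with B2pin2) installs the γ-substituted, β-methyl allylboronate at the primary carbon while retaining the alkene geometry.

**Step 4**
Reactants: 8 (2,4-dihydroxybenzaldehyde), 9 (MOMCl)
Product: 10 (2,4-bis(methoxymethoxy)benzaldehyde)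
Conditions: 9 (2.5 equiv), i-Pr2NEt, CH2Cl2, 0 °C → rt
Reagents that add atoms: MOMCl, COCCl
Why: Bis-MOM protection of the B-ring phenols gives base-stable, mildly acid-labile groups that survive the condensation and oxidation steps and are removed together at the end.

**Step 5**
Reactants: 11 (2,4,6-trihydroxyacetophenone), 9
Product: 12 (1-[2,6-dihydroxy-4-(methoxymethoxy)phenyl]ethanone)
Conditions: 9 (1.0 equiv), K2CO3 (1.1 equiv), acetone, 0 °C
Reagents that add atoms: MOMCl, COCCl
Why: The 4-OH is the only non-chelated and most acidic phenol, so it alone is protected, and the product keeps mirror symmetry (C3 ≡ C5).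

**Step 6**
Reactants: 12, 13 (formaldehyde)
Product: 14 (1-[2,6-dihydroxy-3-(hydroxymethyl)-4-(methoxymethoxy)phenyl]ethanone)
Conditions: aq. CH2O (0.9 equiv), 0.5 M NaOH, THF/H2O, 0 °C → rt
Reagents that add atoms: formaldehyde, C=O
Why: Base-mediated ortho C-hydroxymethylation of the phenoxide (a Lederer–Manasse reaction) occurs at C3, which is equivalent to C5, so no regioisomer arises; substoichiometric CH2O limits bis-hydroxymethylation.

**Step 7 (key step)**
Reactants: 14, 7
Product: 15 (1-{2,6-dihydroxy-4-(methoxymethoxy)-3-[(2R)-5-hydroxy-5-methyl-2-(prop-1-en-2-yl)hexyl]phenyl}ethanone)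
Conditions: 7 (1.5 equiv), TRIP chiral phosphoric acid (10 mol %, enantiomer giving (R)-15), PhMe, 4 Å MS, 50 °C, 24 h
Reagents that add atoms: allylboronate 7 (listed above; pinB–OH is lost)
Why: Proposed new method: acid-promoted loss of water from the hydroxymethyl phenol dearomatises the ring to an o-QM (via the 2'-OH, since the 4'-OH is MOM-capped). The chiral phosphate H-bonds the o-QM oxygen and its P=O binds boron of 7, so the γ-carbon of the E-allylboronate attacks the CH2 terminus in an SE2′ (γ-selective) fashion. This re-aromatises the ring and fixes the (R) centre, because the catalyst pocket distinguishes the two enantiotopic faces of the trisubstituted allyl alkene. The closest known reactions are CPA-catalysed allylboration of aldehydes and BINOL-catalysed boronate additions to in-situ o-QMs.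

**Step 8**
Reactants: 15, 16 (MeI)
Product: 17 (1-{2-hydroxy-6-methoxy-4-(methoxymethoxy)-3-[(2R)-…]phenyl}ethanone)
Conditions: 16 (1.1 equiv), K2CO3 (1.1 equiv), acetone, rt
Reagents that add atoms: MeI, CI
Why: O-Methylation at the non-chelated, unhindered 6'-OH is preferred over the 2'-OH, which is locked in the C=O chelate and buttressed by the 3'-alkyl group; the tertiary alcohol is unreactive.

**Step 9**
Reactants: 17, 10
Product: 18 ((E)-chalcone: 3-[2,4-bis(methoxymethoxy)phenyl]-1-{2-hydroxy-6-methoxy-4-(methoxymethoxy)-3-[(2R)-…]phenyl}prop-2-en-1-one)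
Conditions: 50 % aq. KOH, EtOH, rt, 48 h
Reagents that add atoms: none
Why: Base-mediated Claisen–Schmidt aldol condensation gives the thermodynamic E-enone, and the remote C* centre is not acidic and is untouched.

**Step 10**
Reactants: 18, 19 (H2O2)
Product: 20 ((2R,3R)-2-[2,4-bis(methoxymethoxy)phenyl]-3-hydroxy-5-methoxy-7-(methoxymethoxy)-8-[(2R)-…]chroman-4-one)
Conditions: 30 % H2O2 (5 equiv), 2 M NaOH, N-(9-anthracenylmethyl)cinchoninium or -cinchonidinium bromide (10 mol %, pseudoenantiomer chosen for the ring configuration of 20), PhMe/H2O, 0 °C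
Reagents that add atoms: hydrogen peroxide, OO
Why: Proposed new method: an enantioselective AFO reaction in which the chiral ammonium–hydroperoxide ion pair adds to the enone (Weitz–Scheffer epoxidation) and so sets the epoxide configuration. The 2'-phenoxide then opens the benzylic epoxide carbon in a 6-endo fashion with inversion, giving the 2,3-trans (2R,3R) dihydroflavonol; C3 is thermodynamically trans. The closest known reactions are PTC asymmetric chalcone epoxidation and the racemic AFO reaction.

**Step 11**
Reactants: 20
Product: 21 (target)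
Conditions: 2 M HCl/MeOH/THF (1:5:5), 40 °C, 12 h
Reagents that add atoms: none (MOM groups are lost as CH2O/MeOH)
Why: Acidolysis of the three aryl MOM acetals releases the phenols, and the mild acid leaves the isopropenyl group, tertiary alcohol, aryl methyl ether and the 2,3-trans stereocentres intact.

## Compound list
1 | 6-methylhept-5-en-2-one | CC(=O)CCC=C(C)C | starting material
2 | methylmagnesium bromide | C[Mg]Br | reagent
3 | 2,6-dimethylhept-5-en-2-ol | CC(C)=CCCC(C)(C)O | intermediate
4 | tert-butyl hydroperoxide | CC(C)(C)OO | reagent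
5 | (E)-2,6-dimethylhept-2-ene-1,6-diol | OC/C(C)=C/CCC(C)(C)O | intermediate
6 | bis(pinacolato)diboron | CC1(C)OB(OC1(C)C)B1OC(C)(C)C(C)(C)O1 | reagent
7 | (E)-allyl pinacolboronate | CC1(C)OB(OC1(C)C)C/C(C)=C/CCC(C)(C)O | intermediate
8 | 2,4-dihydroxybenzaldehyde | O=Cc1ccc(O)cc1O | starting material
9 | chloromethyl methyl ether | COCCl | reagent
10 | 2,4-bis(methoxymethoxy)benzaldehyde | COCOc1ccc(C=O)c(OCOC)c1 | intermediate
11 | 2,4,6-trihydroxyacetophenone | CC(=O)c1c(O)cc(O)cc1O | starting material
12 | 4-O-MOM phloroacetophenone | CC(=O)c1c(O)cc(OCOC)cc1O | intermediate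
13 | formaldehyde | C=O | reagent
14 | 3-hydroxymethyl derivative of 12 | CC(=O)c1c(O)c(CO)c(OCOC)cc1O | intermediate
15 | 3-[(2R)-lavandulyl-hydrate] acetophenone | C=C(C)[C@H](CCC(C)(C)O)Cc1c(O)c(C(C)=O)c(O)cc1OCOC | intermediate
16 | methyl iodide | CI | reagent
17 | 6'-O-methyl acetophenone | C=C(C)[C@H](CCC(C)(C)O)Cc1c(O)c(C(C)=O)c(OC)cc1OCOC | intermediate
18 | (E)-chalcone | C=C(C)[C@H](CCC(C)(C)O)Cc1c(O)c(C(=O)/C=C/c2ccc(OCOC)cc2OCOC)c(OC)cc1OCOC | intermediate
19 | hydrogen peroxide | OO | reagent
20 | tris-MOM (2R,3R)-dihydroflavonol | C=C(C)[C@H](CCC(C)(C)O)Cc1c(OCOC)cc(OC)c2c1O[C@H](c1ccc(OCOC)cc1OCOC)[C@@H](O)C2=O | intermediate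
21 | target: (2R,3R)-2-(2,4-dihydroxyphenyl)-3,7-dihydroxy-8-[(2R)-5-hydroxy-5-methyl-2-(prop-1-en-2-yl)hexyl]-5-methoxychroman-4-one | C=C(C)[C@H](CCC(C)(C)O)Cc1c(O)cc(OC)c2c1O[C@H](c1ccc(O)cc1O)[C@@H](O)C2=O | target

**Total steps:** 11 (3 to the allylboronate, 1 for the B-ring aldehyde, 7 on the A-ring and C-ring path).
**Longest linear sequence:** 8 steps (1 → 2 → 3 → 7 → 8 → 9 → 10 → 11).

**Three steps most likely to fail:**
1. **Step 7 (enantioselective o-QM allylation).** The risks are low ee, o-QM dimerisation or [4+2] with the allyl alkene, and α-attack.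
   - Fallback: set C* by Evans alkylation of N-(3-methylbut-3-enoyl)oxazolidinone with prenyl bromide. Then selectively epoxidise the trisubstituted alkene and reduce with LiAlH4, which removes the auxiliary and opens the epoxide to the tertiary alcohol. Convert the primary alcohol to the iodide and couple it by Ni-catalysed cross-electrophile coupling with the 3'-bromoacetophenone.
2. **Step 10 (asymmetric AFO).** The risks are modest ee with the free phenoxide and aurone by-products.
   - Fallback: epoxidise the 2'-O-MOM chalcone with La-BINOL-Ph3P=O/CMHP or Juliá–Colonna conditions, then remove the 2'-MOM and cyclise with base (6-endo, inversion).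
3. **Step 8 (regioselective mono-O-methylation).** 2'-OMe or bis-methyl products would block ring closure.
   - Fallback: methylate at the symmetric stage, before the key step. Mono-methylate 12 to give the 2-hydroxy-6-methoxy compound, where the 2/6 positions are still equivalent. Then do a PhB(OH)2-directed ortho-hydroxymethylation at C3, next to the free OH, and continue with steps 7, 9, 10 and 11.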